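# Comazaphilone G by nickel-catalysed alkyne insertion into a chiral cyclobutanone

Atom numbers follow the isochromene skeleton throughout: pyran C1H2–O2–C3=C4, ring fusion C4a=C8a, carbocycle C5H2–C6–C7–C8(=O).

## Analysis of the target

Comazaphilone G is a 6,7-dihydro-1H-isochromen-8(5H)-one. A 2H-pyran ring (C1H2–O2–C3=C4–C4a=C8a) is fused through the C4a=C8a double bond to a cyclohexenone ring (C4a–C5H2–C6–C7–C8(=O)–C8a), and C3 carries an (E)-prop-1-enyl group. O2, the two ring double bonds and the C8 ketone form one push–pull system (a doubly vinylogous ester), extended by the propenyl group. The only stereocentres are C6 and C7, adjacent and both S. C7 is a tertiary carbinol with the methyl group, lying between C6 and the ketone. C6 is a secondary carbinol esterified with 4-hydroxy-2-methoxy-6-methylbenzoic acid, and the two oxygens are cis on the ring. The sensitive points are: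
- the dienol ether (acid plus water);
- the C6 acyloxy group, which can be expelled after deprotonation of the vinylogously acidic C5 methylene (base);
- the tertiary α-ketol and the free phenol;
- the alkenes, which exclude a final hydrogenolysis.

The hard parts are the cis tertiary/secondary diol next to a ketone as one enantiomer, the tetrasubstituted C4a=C8a alkene with two different branches (C1 and C4), and a di-ortho-substituted benzoate on a hindered alcohol. The strategy rests on one observation: C5, C6, C7 and C8 are the four ring carbons of a cyclobutanone that can carry both stereocentres, and C8a and C4a are the two carbons of an alkyne. Inserting that alkyne into the C8–C5 bond gives the carbocycle with every substituent in place.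

## Retrosynthetic reasoning

**Ester and phenol (29 ⇐ 28 ⇐ 20 + 27).** The C6–O acyl bond is cut last. An acyloxy group at C6 is a leaving group for vinylogous elimination and would be a liability in every earlier step. In diol 20 the secondary C6–OH is far more reactive than the tertiary C7–OH, so no protection of C7 is needed. The phenol is masked as a silyl ether because fluoride is the only final deprotection that leaves the alkenes, the dienol ether and the ester alone. Acid chloride 27 is made in the flask from bis-silyl compound 26.

**Pyran ring (20 ⇐ 19).** The O2–C3 bond is cut. In triol 19 the alkyne is conjugated to the enone, so C3 is the electrophilic terminus. The C1 hydroxyl can reach it only in a 6-endo-dig sense, so a π-acid should close the ring and set the C3=C4 enol ether in one atom-economic step.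

**Side chain and unmasking (19 ⇐ 18 ⇐ 16 + 17).** The C3–propenyl bond is cut at the sp–sp2 junction. The (E)-geometry is bought with bromide 17 and kept by the coupling. One acid treatment of 18 then frees the C1, C6 and C7 hydroxyls together.

**Carbocycle (16 ⇐ 15 ⇐ 10 + 14).** Both C8–C8a and C4a–C5 are cut. This splits the cyclohexenone into cyclobutanone 10, which holds C5–C8 with both stereocentres as a cis-fused acetonide, and diyne 14, which holds C1, C8a, C4a, C4 and C3. The forward reaction must insert the internal alkyne of 14 into the C8–C5 bond of 10, with C8 bonding to the carbon that carries C1. The gain is convergence: two small fragments give the whole carbocycle, C1 and C4 are differentiated from the start by the unsymmetrical diyne, and no stereocentre has to be made on the six-membered ring. The acetonide is preferred to two silyl ethers because it is small next to the C8 carbonyl and comes off together with the C1 silyl ether.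

**Diyne (14 ⇐ 13 ⇐ 12 ⇐ 11).** The C1–C8a bond is cut. Mono-metalation of the symmetrical bis-silyl diyne 11 gives 12, hydroxymethylation gives 13 and silylation gives 14. The remaining trimethylsilyl cap shields the second alkyne in the key step and is later the handle for the side chain.

**Cyclobutanone (10 ⇐ 9 ⇐ 8 ⇐ 7 ⇐ 6 ⇐ 5 ⇐ 4 ⇐ 3 ⇐ 1).** The cis-diol is cut back to the C6=C7 alkene of cyclobutene 5, because a syn-dihydroxylation is the one reaction that guarantees the cis relationship. A direct [2+2] assembly from a methyl(alkoxy)ketene and an enol ether was not adopted, for two reasons: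
- it should place the methyl group, the sterically larger ketene substituent, cis to the enol ether oxygen, giving mainly the trans-dioxygenated ring;
- the planar ketene carries no chirality.

In 5 the benzyloxy-bearing carbon is the future C8. It directs the dihydroxylation to the opposite face, then serves as the carbinol for a lipase resolution (8 to 9), and is finally oxidized to the ketone. Cyclobutene 5 comes from the acyloin-derived ketone 3 by regioselective enol triflate formation and methyl cross-coupling, and 3 from commercial 1.

**Aryl acid (26 ⇐ 25 ⇐ 24 ⇐ 23 ⇐ 22 ⇐ 21).** Methyl orsellinate 21 has both phenols free, but only the 2-hydroxyl is hydrogen-bonded to the ester. Benzylation therefore goes to O4, methylation then to O2, and saponification, hydrogenolysis and silylation give 26.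

## Alternatives that were turned down

**Alternative 1: transannular aldol condensation across a ten-membered oxacycle.**
- Disconnection: the C4a=C8a double bond, leaving the ten-membered keto vinylogous ester A1, which contains all ten peripheral atoms of the bicycle.
- Forward key step: base enolizes the C8 ketone toward C8a (C7 is quaternary), C8a attacks the vinylogous ester carbonyl C4a across the ring, and dehydration gives the bis-silyl ether A2 of the target.
- For it: both six-membered rings form at once, the ester and the propenyl group are already in place, and only desilylation remains. On ring count per step and on end-game length it is stronger than the chosen route.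
- Against it: A1 is a medium ring that is hard to close. C4a is a poorly electrophilic vinylogous ester carbonyl. The basic conditions offer two eliminations: the C8a enolate has O2 in the β-position as a vinylogous carboxylate leaving group, and the C5 protons next to C4a have the C6 acyloxy group β to them. The two stereocentres would also need a separate acyclic synthesis.
- Comparison: the chosen route gives up the double ring closure. In return it has a base-free, neutral key step, a convergent union of two small fragments, and stereocentres carried in a rigid ring.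

**Alternative 2: oxocarbenium closure from a methoxymethyl dienol ether.**
- Disconnection: the C1–C8a bond, with C1 coming from the acetal carbon of the methoxymethyl dienol ether A3.
- Forward key step: a silyl triflate Lewis acid ionizes A3 to the O2=C1H2 oxocarbenium ion, C8a attacks it to close the pyran, and loss of the C8a proton restores the enone, giving the phenol acetate A4 of the target.
- For it: C1 comes from the cheapest one-carbon source. Ring size enforces the regiochemistry, since attack through C4 would give a four-membered ring. The ester is installed before ring closure, so A4 is one deacetylation from the target. On late-stage convergence it is equal to or better than the chosen route.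
- Against it: A3 needs O-alkylation of an ambident enolate with control of O- against C-alkylation and of the enol ether geometry (O2 cis to C4a), and it is hydrolytically labile. A strong silyl Lewis acid must be used beside a free tertiary hydroxyl, an aryl acetate and the C6 ester. C8a is the α-carbon of an enone and only weakly nucleophilic. The carbocycle with its stereocentres still has to be made by other means.
- Comparison: the chosen route makes the carbocycle and attaches C1 in one catalytic step and needs no strong Lewis acid.

**Alternative 3: intramolecular Wittig olefination of a crotonate ester.**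
- Disconnection: the C3=C4 double bond, leaving phosphorus ylide A5 with the C1 oxygen acylated by a crotonyl group.
- Forward key step: the vinylogously stabilized ylide at C4 attacks the ester carbonyl C3, and loss of the phosphine oxide closes the pyran with the (E)-propenyl group in place, giving the bis-silylated core A6.
- For it: pyran and side chain arise in one step from an inexpensive crotonyl unit, without palladium, copper or gold. After the carbocycle it is shorter than the chosen sequence (one step against steps 12, 13 and 15).
- Against it: a ylide conjugated to an enone is a poor nucleophile for an ester carbonyl, and the crotonate is also a Michael acceptor. The phosphonium precursor needs a C4 halide next to the C1 ester, so two differently functionalized allylic methylene groups must sit on one tetrasubstituted enone. The base used to form the ylide can expel the C6 oxygen through C5 deprotonation. A6 still needs selective desilylation at C6 beside C7.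
- Comparison: the chosen route pays two more steps. In return C1 and C4 are told apart from the outset by the unsymmetrical diyne, and the C3=C4 bond arises by an addition under neutral conditions.

Key step: step 11

Remark on the chemistry (assumption): compounds 3 to 8 are racemic and are drawn as the enantiomer that is carried on. The lipase in step 7 is assumed to follow the usual empirical preference for acylating the R-configured secondary carbinol.

## Route

Step 1
Reactants: 1 1,2-bis(trimethylsilyloxy)cyclobutene
Product: 3 2-(benzyloxy)cyclobutanone (racemic), via 2-hydroxycyclobutanone 2 (not isolated)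
Conditions: BnOH, HCl in Et2O, 0 °C → reflux
Reagents that add atoms: benzyl alcohol, OCc1ccccc1
Why: Acid cleaves the bis-silyl enediol ether to acyloin 2, whose hemiketal with benzyl alcohol tautomerises through the enediol to the α-benzyloxy ketone (acid-catalysed acyloin etherification), a known route to 2-alkoxycyclobutanones.

Step 2
Reactants: 3 2-(benzyloxy)cyclobutanone
Product: 4 4-(benzyloxy)cyclobut-1-en-1-yl trifluoromethanesulfonate (racemic)
Conditions: LiN(iPr)2, THF, −78 °C; then N-(5-chloropyridin-2-yl)bis(trifluoromethanesulfonimide), −78 → −20 °C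
Reagents that add atoms: N-(5-chloropyridin-2-yl)-1,1,1-trifluoro-N-(trifluoromethylsulfonyl)methanesulfonamide, FC(F)(F)S(=O)(=O)N(c1ccc(Cl)cn1)S(=O)(=O)C(F)(F)F
Why: Kinetic enolization of an α-alkoxy ketone with a hindered amide base should take the CH2 proton remote from the benzyloxy group, and O-sulfonylation of the enolate gives the enol triflate; the benzyloxy group is α and not β to the carbonyl, so the enolate has no elimination path.

Step 3
Reactants: 4 4-(benzyloxy)cyclobut-1-en-1-yl trifluoromethanesulfonate
Product: 5 {[(2-methylcyclobut-2-en-1-yl)oxy]methyl}benzene (racemic)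
Conditions: MeZnCl, Pd(PPh3)4 (5 mol %), THF, 0 °C → rt
Reagents that add atoms: methylzinc chloride, C[Zn]Cl
Why: Negishi coupling of an enol triflate; oxidative addition into the C–O triflate bond is easy, the methyl group cannot undergo β-hydride elimination, and the allylic benzyl ether is too poor a leaving group to ionize.

Step 4
Reactants: 5 {[(2-methylcyclobut-2-en-1-yl)oxy]methyl}benzene
Product: 6 rac-(1S,2S,4S)-4-(benzyloxy)-1-methylcyclobutane-1,2-diol
Conditions: K2OsO4·2H2O (2 mol %), N-methylmorpholine N-oxide, acetone/H2O, rt
Reagents that add atoms: N-methylmorpholine N-oxide, C[N+]1([O-])CCOCC1; water, O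
Why: Osmium-catalysed syn-dihydroxylation delivers both oxygens to one face, which sets the cis relationship of the future C6 and C7 oxygens, and should attack the face opposite the allylic benzyloxy group, which ties the diol configuration to that of the benzyloxy carbon; any minor diastereomer is removed here because it would erode the resolution in step 7.

Step 5
Reactants: 6 rac-(1S,2S,4S)-4-(benzyloxy)-1-methylcyclobutane-1,2-diol
Product: 7 rac-(1S,5R,6S)-6-(benzyloxy)-3,3,5-trimethyl-2,4-dioxabicyclo[3.2.0]heptane
Conditions: 2,2-dimethoxypropane, PPTS (cat.), CH2Cl2, rt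
Reagents that add atoms: 2,2-dimethoxypropane, COC(C)(C)OC
Why: Acid-catalysed transketalization; a cis-1,2-diol on a four-membered ring is nearly eclipsed and closes readily to the cis-fused dioxolane.

Step 6
Reactants: 7 rac-(1S,5R,6S)-6-(benzyloxy)-3,3,5-trimethyl-2,4-dioxabicyclo[3.2.0]heptane
Product: 8 rac-(1S,5R,6S)-3,3,5-trimethyl-2,4-dioxabicyclo[3.2.0]heptan-6-ol
Conditions: H2 (1 atm), Pd/C, EtOAc, rt
Reagents that add atoms: none
Why: Hydrogenolysis of a benzyl ether under neutral conditions, which leave the acetonide untouched.

Step 7
Reactants: 8 rac-(1S,5R,6S)-3,3,5-trimethyl-2,4-dioxabicyclo[3.2.0]heptan-6-ol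
Product: 9 (1S,5R,6S)-3,3,5-trimethyl-2,4-dioxabicyclo[3.2.0]heptan-6-ol
Conditions: Candida antarctica lipase B (immobilised), vinyl acetate, tBuOMe, 30 °C, run just past half conversion
Reagents that add atoms: none
Why: Lipase-catalysed kinetic resolution by irreversible transesterification; the carbinol lies between a CH2 and a quaternary carbon, the size difference these enzymes discriminate best, and the R-carbinol should be acetylated so that the needed 6S alcohol is recovered, its purity rising with conversion.

Step 8
Reactants: 9 (1S,5R,6S)-3,3,5-trimethyl-2,4-dioxabicyclo[3.2.0]heptan-6-ol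
Product: 10 (1S,5S)-3,3,5-trimethyl-2,4-dioxabicyclo[3.2.0]heptan-6-one
Conditions: Dess–Martin periodinane, CH2Cl2, 0 °C → rt
Reagents that add atoms: none
Why: Dess–Martin oxidation of a secondary alcohol under near-neutral, non-enolizing conditions; the carbinol stereocentre is removed while the two acetonide-bearing centres (future C6 and C7, both S) are untouched.

Step 9
Reactants: 11 1,4-bis(trimethylsilyl)buta-1,3-diyne
Product: 13 5-(trimethylsilyl)penta-2,4-diyn-1-ol, via lithium 4-(trimethylsilyl)buta-1,3-diyn-1-ide 12 (not isolated)
Conditions: MeLi·LiBr (1 equiv), THF, 0 °C → rt; then (CH2O)n, −78 °C → rt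
Reagents that add atoms: formaldehyde (as paraformaldehyde), C=O
Why: One equivalent of methyllithium removes a single alkynyl silyl group by attack at silicon, and the resulting lithium acetylide adds to formaldehyde (acetylide hydroxymethylation).

Step 10
Reactants: 13 5-(trimethylsilyl)penta-2,4-diyn-1-ol
Product: 14 tert-butyldimethyl{[5-(trimethylsilyl)penta-2,4-diyn-1-yl]oxy}silane
Conditions: TBSCl, imidazole, CH2Cl2, rt
Reagents that add atoms: tert-butyl(chloro)dimethylsilane, CC(C)(C)[Si](C)(C)Cl
Why: Standard silylation of a primary alcohol; the silyl ether is inert to zerovalent nickel and is too poor a leaving group for propargylic ionization.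

Step 11
Reactants: 10 (1S,5S)-3,3,5-trimethyl-2,4-dioxabicyclo[3.2.0]heptan-6-one; 14 tert-butyldimethyl{[5-(trimethylsilyl)penta-2,4-diyn-1-yl]oxy}silane
Product: 15 (3aS,7aS)-5-{[(tert-butyldimethylsilyl)oxy]methyl}-2,2,3a-trimethyl-6-[(trimethylsilyl)ethynyl]-7,7a-dihydro-1,3-benzodioxol-4(3aH)-one
Conditions: Ni(cod)2 (10 mol %), PCy3 (20 mol %), toluene, 100 °C, slow addition of 14
Reagents that add atoms: none
Why: Zerovalent nickel binds the C8 ketone of 10 and the internal alkyne of 14 and couples them oxidatively to a spiro oxanickelacyclopentene in which C8 is bonded to C8a; β-carbon elimination then opens the strained ring at C8–C5 to a seven-membered nickelacycle, and C(sp3)–C(sp2) reductive elimination joins C5 to C4a and returns zerovalent nickel. The closest known reaction type is the nickel-catalysed intermolecular insertion of internal alkynes into cyclobutanones to give cyclohex-2-enones under these conditions. The cyclohexenone ring is closed not by an end-to-end cyclization but by a two-carbon ring expansion (formal [4+2]), the last bond arising by reductive elimination from the seven-membered metallacycle. No stereocentre is formed; C6 and C7 keep their configuration because no bond to either is broken and C7 has no hydrogen through which it could epimerise. Three selectivities are needed: the alkyne carbon bearing CH2OSi must bond to C8, which the conjugating alkynyl substituent secures by preferring the carbon attached to nickel, as in other nickel couplings of conjugated diynes and enynes with carbonyl groups; the silyl-capped alkyne must stay out, for which its trimethylsilyl group shields it and sets its two directing effects against each other; and C8–C5 rather than C8–C7 must cleave, which follows because nickel then carries a primary alkyl instead of a fully substituted, oxygen-bearing carbon. Ring strain of the bicyclic ketone drives the cleavage, and slow addition of 14 should hold back alkyne oligomerization.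

Step 12
Reactants: 15 (3aS,7aS)-5-{[(tert-butyldimethylsilyl)oxy]methyl}-2,2,3a-trimethyl-6-[(trimethylsilyl)ethynyl]-7,7a-dihydro-1,3-benzodioxol-4(3aH)-one
Product: 16 (3aS,7aS)-5-{[(tert-butyldimethylsilyl)oxy]methyl}-6-ethynyl-2,2,3a-trimethyl-7,7a-dihydro-1,3-benzodioxol-4(3aH)-one
Conditions: K2CO3 (cat.), MeOH, 0 °C, short reaction time
Reagents that add atoms: none
Why: Methanolysis of an alkynyl–silicon bond, far faster than cleavage of the silyl ether or the acetonide; low temperature and a catalytic amount of base limit methanol addition to the enynone and elimination of the C6 oxygen.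

Step 13
Reactants: 16 (3aS,7aS)-5-{[(tert-butyldimethylsilyl)oxy]methyl}-6-ethynyl-2,2,3a-trimethyl-7,7a-dihydro-1,3-benzodioxol-4(3aH)-one; 17 (E)-1-bromoprop-1-ene
Product: 18 (3aS,7aS)-5-{[(tert-butyldimethylsilyl)oxy]methyl}-2,2,3a-trimethyl-6-[(3E)-pent-3-en-1-yn-1-yl]-7,7a-dihydro-1,3-benzodioxol-4(3aH)-one
Conditions: PdCl2(PPh3)2 (5 mol %), copper iodide CuI (10 mol %), Et3N, THF, rt
Reagents that add atoms: none
Why: Sonogashira coupling of a terminal alkyne with an alkenyl bromide proceeds with retention of the alkene geometry, so the (E)-propenyl unit of 17 is transferred unchanged; a tertiary amine is used so that no amine can add to the enynone.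

Step 14
Reactants: 18 (3aS,7aS)-5-{[(tert-butyldimethylsilyl)oxy]methyl}-2,2,3a-trimethyl-6-[(3E)-pent-3-en-1-yn-1-yl]-7,7a-dihydro-1,3-benzodioxol-4(3aH)-one
Product: 19 (5S,6S)-5,6-dihydroxy-2-(hydroxymethyl)-6-methyl-3-[(3E)-pent-3-en-1-yn-1-yl]cyclohex-2-en-1-one
Conditions: 2 M HCl aq./THF, rt
Reagents that add atoms: none
Why: Aqueous acid hydrolyses the acetonide and the primary silyl ether in one operation; C7 is quaternary, so the β-hydroxy ketone cannot dehydrate, and any pyran that already forms under the acid is the product of step 15.

Step 15
Reactants: 19 (5S,6S)-5,6-dihydroxy-2-(hydroxymethyl)-6-methyl-3-[(3E)-pent-3-en-1-yn-1-yl]cyclohex-2-en-1-one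
Product: 20 (6S,7S)-6,7-dihydroxy-7-methyl-3-[(E)-prop-1-en-1-yl]-6,7-dihydro-1H-isochromen-8(5H)-one
Conditions: Ph3PAuNTf2 (5 mol %), CH2Cl2, rt
Reagents that add atoms: none
Why: Gold-catalysed hydroalkoxylation of the alkyne by the C1 hydroxyl in the 6-endo-dig mode; attack at C3 is favoured because C3 is the terminus of the alkyne conjugated to the enone and bears the cation-stabilizing propenyl group, whereas 5-exo attack at C4 has neither advantage, and the C6 and C7 hydroxyls cannot reach the alkyne without forming a bridged ring.

Step 16
Reactants: 21 methyl orsellinate (methyl 2,4-dihydroxy-6-methylbenzoate)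
Product: 22 methyl 4-(benzyloxy)-2-hydroxy-6-methylbenzoate
Conditions: BnBr (1.05 equiv), K2CO3, acetone, reflux
Reagents that add atoms: benzyl bromide, BrCc1ccccc1
Why: Williamson etherification; the 4-hydroxyl is the more acidic and is not tied up in the hydrogen bond to the ester carbonyl, so it is alkylated selectively.

Step 17
Reactants: 22 methyl 4-(benzyloxy)-2-hydroxy-6-methylbenzoate
Product: 23 methyl 4-(benzyloxy)-2-methoxy-6-methylbenzoate
Conditions: MeI, K2CO3, DMF, 50 °C
Reagents that add atoms: iodomethane, CI
Why: O-Methylation of the remaining, hydrogen-bonded phenol under more forcing Williamson conditions.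

Step 18
Reactants: 23 methyl 4-(benzyloxy)-2-methoxy-6-methylbenzoate
Product: 24 4-(benzyloxy)-2-methoxy-6-methylbenzoic acid
Conditions: KOH, DMSO/H2O, 90 °C; then HCl aq.
Reagents that add atoms: potassium hydroxide, [K+].[OH-]
Why: Saponification of a di-ortho-substituted benzoate needs poorly solvated hydroxide and heat; the benzyl and methyl ethers are stable to it.

Step 19
Reactants: 24 4-(benzyloxy)-2-methoxy-6-methylbenzoic acid
Product: 25 4-hydroxy-2-methoxy-6-methylbenzoic acid
Conditions: H2 (1 atm), Pd/C, EtOAc/MeOH, rt
Reagents that add atoms: none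
Why: Hydrogenolysis of the aryl benzyl ether, done here because no hydrogenation is possible once the fragment is joined to the alkenes of the core.

Step 20
Reactants: 25 4-hydroxy-2-methoxy-6-methylbenzoic acid
Product: 26 tert-butyldimethylsilyl 4-[(tert-butyldimethylsilyl)oxy]-2-methoxy-6-methylbenzoate
Conditions: TBSCl (2.2 equiv), imidazole, DMF, rt
Reagents that add atoms: tert-butyl(chloro)dimethylsilane, CC(C)(C)[Si](C)(C)Cl
Why: Silylation of both the phenol and the carboxylic acid; the silyl ester is used directly as a masked acid chloride in step 21.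

Step 21
Reactants: 26 tert-butyldimethylsilyl 4-[(tert-butyldimethylsilyl)oxy]-2-methoxy-6-methylbenzoate; 20 (6S,7S)-6,7-dihydroxy-7-methyl-3-[(E)-prop-1-en-1-yl]-6,7-dihydro-1H-isochromen-8(5H)-one
Product: 28 (6S,7S)-7-hydroxy-7-methyl-8-oxo-3-[(E)-prop-1-en-1-yl]-5,6,7,8-tetrahydro-1H-isochromen-6-yl 4-[(tert-butyldimethylsilyl)oxy]-2-methoxy-6-methylbenzoate, via 4-[(tert-butyldimethylsilyl)oxy]-2-methoxy-6-methylbenzoyl chloride 27 (not isolated)
Conditions: (COCl)2, DMF (cat.), CH2Cl2, 0 °C → rt, evaporate; then 20, Et3N, DMAP (cat.), CH2Cl2, 0 °C → rt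
Reagents that add atoms: none
Why: A silyl ester is converted by oxalyl chloride and catalytic DMF into the acid chloride under neutral conditions that spare the aryl silyl ether; DMAP-catalysed acylation then takes the secondary C6 hydroxyl, because the tertiary C7 hydroxyl next to the ketone is far less nucleophilic, and C6 keeps its configuration since only the O–H bond reacts.

Step 22
Reactants: 28 (6S,7S)-7-hydroxy-7-methyl-8-oxo-3-[(E)-prop-1-en-1-yl]-5,6,7,8-tetrahydro-1H-isochromen-6-yl 4-[(tert-butyldimethylsilyl)oxy]-2-methoxy-6-methylbenzoate
Product: 29 comazaphilone G, (6S,7S)-7-hydroxy-7-methyl-8-oxo-3-[(E)-prop-1-en-1-yl]-5,6,7,8-tetrahydro-1H-isochromen-6-yl 4-hydroxy-2-methoxy-6-methylbenzoate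
Conditions: Bu4NF, AcOH (1:1), THF, 0 °C
Reagents that add atoms: none
Why: Fluoride cleaves an aryl silyl ether within minutes; buffering with acetic acid keeps the medium from becoming basic, so the C6 ester is not expelled through C5 deprotonation and the dienol ether is not exposed to acid.

## Compound list

1 | 1,2-bis(trimethylsilyloxy)cyclobutene | C[Si](C)(C)OC1=C(O[Si](C)(C)C)CC1 | starting material
2 | 2-hydroxycyclobutanone (racemic) | O=C1CCC1O | intermediate (not isolated)
3 | 2-(benzyloxy)cyclobutanone (racemic) | O=C1CCC1OCc1ccccc1 | intermediate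
4 | 4-(benzyloxy)cyclobut-1-en-1-yl trifluoromethanesulfonate (racemic) | O=S(=O)(OC1=CCC1OCc1ccccc1)C(F)(F)F | intermediate
5 | {[(2-methylcyclobut-2-en-1-yl)oxy]methyl}benzene (racemic) | CC1=CCC1OCc1ccccc1 | intermediate
6 | rac-(1S,2S,4S)-4-(benzyloxy)-1-methylcyclobutane-1,2-diol (racemate, one enantiomer drawn) | C[C@]1(O)[C@@H](O)C[C@@H]1OCc1ccccc1 | intermediate
7 | rac-(1S,5R,6S)-6-(benzyloxy)-3,3,5-trimethyl-2,4-dioxabicyclo[3.2.0]heptane (racemate, one enantiomer drawn) | C[C@]12OC(C)(C)O[C@H]1C[C@@H]2OCc1ccccc1 | intermediate
8 | rac-(1S,5R,6S)-3,3,5-trimethyl-2,4-dioxabicyclo[3.2.0]heptan-6-ol (racemate, one enantiomer drawn) | C[C@]12OC(C)(C)O[C@H]1C[C@@H]2O | intermediate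
9 | (1S,5R,6S)-3,3,5-trimethyl-2,4-dioxabicyclo[3.2.0]heptan-6-ol (single enantiomer) | C[C@]12OC(C)(C)O[C@H]1C[C@@H]2O | intermediate
10 | (1S,5S)-3,3,5-trimethyl-2,4-dioxabicyclo[3.2.0]heptan-6-one (acetonide of cis-(2S,3S)-2,3-dihydroxy-2-methylcyclobutanone) | C[C@]12OC(C)(C)O[C@H]1CC2=O | intermediate
11 | 1,4-bis(trimethylsilyl)buta-1,3-diyne | C[Si](C)(C)C#CC#C[Si](C)(C)C | starting material
12 | lithium 4-(trimethylsilyl)buta-1,3-diyn-1-ide | [Li]C#CC#C[Si](C)(C)C | intermediate (not isolated)
13 | 5-(trimethylsilyl)penta-2,4-diyn-1-ol | OCC#CC#C[Si](C)(C)C | intermediate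
14 | tert-butyldimethyl{[5-(trimethylsilyl)penta-2,4-diyn-1-yl]oxy}silane | C[Si](C)(C)C#CC#CCO[Si](C)(C)C(C)(C)C | intermediate
15 | (3aS,7aS)-5-{[(tert-butyldimethylsilyl)oxy]methyl}-2,2,3a-trimethyl-6-[(trimethylsilyl)ethynyl]-7,7a-dihydro-1,3-benzodioxol-4(3aH)-one | C[Si](C)(C)C#CC1=C(CO[Si](C)(C)C(C)(C)C)C(=O)[C@@]2(C)OC(C)(C)O[C@H]2C1 | intermediate
16 | (3aS,7aS)-5-{[(tert-butyldimethylsilyl)oxy]methyl}-6-ethynyl-2,2,3a-trimethyl-7,7a-dihydro-1,3-benzodioxol-4(3aH)-one | C#CC1=C(CO[Si](C)(C)C(C)(C)C)C(=O)[C@@]2(C)OC(C)(C)O[C@H]2C1 | intermediate
17 | (E)-1-bromoprop-1-ene | C/C=C/Br | starting material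
18 | (3aS,7aS)-5-{[(tert-butyldimethylsilyl)oxy]methyl}-2,2,3a-trimethyl-6-[(3E)-pent-3-en-1-yn-1-yl]-7,7a-dihydro-1,3-benzodioxol-4(3aH)-one | C/C=C/C#CC1=C(CO[Si](C)(C)C(C)(C)C)C(=O)[C@@]2(C)OC(C)(C)O[C@H]2C1 | intermediate
19 | (5S,6S)-5,6-dihydroxy-2-(hydroxymethyl)-6-methyl-3-[(3E)-pent-3-en-1-yn-1-yl]cyclohex-2-en-1-one | C/C=C/C#CC1=C(CO)C(=O)[C@@](C)(O)[C@@H](O)C1 | intermediate
20 | (6S,7S)-6,7-dihydroxy-7-methyl-3-[(E)-prop-1-en-1-yl]-6,7-dihydro-1H-isochromen-8(5H)-one | C/C=C/C1=CC2=C(CO1)C(=O)[C@@](C)(O)[C@@H](O)C2 | intermediate
21 | methyl orsellinate (methyl 2,4-dihydroxy-6-methylbenzoate) | COC(=O)c1c(C)cc(O)cc1O | starting material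
22 | methyl 4-(benzyloxy)-2-hydroxy-6-methylbenzoate | COC(=O)c1c(C)cc(OCc2ccccc2)cc1O | intermediate
23 | methyl 4-(benzyloxy)-2-methoxy-6-methylbenzoate | COC(=O)c1c(C)cc(OCc2ccccc2)cc1OC | intermediate
24 | 4-(benzyloxy)-2-methoxy-6-methylbenzoic acid | OC(=O)c1c(C)cc(OCc2ccccc2)cc1OC | intermediate
25 | 4-hydroxy-2-methoxy-6-methylbenzoic acid | OC(=O)c1c(C)cc(O)cc1OC | intermediate
26 | tert-butyldimethylsilyl 4-[(tert-butyldimethylsilyl)oxy]-2-methoxy-6-methylbenzoate | CC(C)(C)[Si](C)(C)OC(=O)c1c(C)cc(O[Si](C)(C)C(C)(C)C)cc1OC | intermediate
27 | 4-[(tert-butyldimethylsilyl)oxy]-2-methoxy-6-methylbenzoyl chloride | ClC(=O)c1c(C)cc(O[Si](C)(C)C(C)(C)C)cc1OC | intermediate (not isolated)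
28 | (6S,7S)-7-hydroxy-7-methyl-8-oxo-3-[(E)-prop-1-en-1-yl]-5,6,7,8-tetrahydro-1H-isochromen-6-yl 4-[(tert-butyldimethylsilyl)oxy]-2-methoxy-6-methylbenzoate | C/C=C/C1=CC2=C(CO1)C(=O)[C@@](C)(O)[C@@H](OC(=O)c3c(C)cc(O[Si](C)(C)C(C)(C)C)cc3OC)C2 | intermediate
29 | comazaphilone G, (6S,7S)-7-hydroxy-7-methyl-8-oxo-3-[(E)-prop-1-en-1-yl]-5,6,7,8-tetrahydro-1H-isochromen-6-yl 4-hydroxy-2-methoxy-6-methylbenzoate | C/C=C/C1=CC2=C(CO1)C(=O)[C@@](C)(O)[C@@H](OC(=O)c1c(C)cc(O)cc1OC)C2 | target

## Step count and least certain steps

Total: 22 steps. Longest linear sequence: 15 steps (steps 1 to 8, 11 to 15, 21 and 22). The diyne branch (steps 9 and 10) and the aryl branch (steps 16 to 20) are convergent side lines.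

**Step 11 (key step).**
- Risk: the ketone next to the fully substituted C7 may enter the oxidative coupling too slowly, so that nickel-mediated oligomerization of the diyne takes over. The alkylnickel intermediate may also lose the C6 oxygen by β-elimination before the reductive elimination.
- Fallback: it sets out from 10 and 14 and comes back at 15, and it separates bond formation from bond cleavage. The propargylic alkyne of 14 is converted with Ti(OiPr)4 and iPrMgCl at −50 °C into its low-valent titanium complex, which adds stoichiometrically to the ketone of 10 at the CH2OSi-bearing carbon. An iodine quench of the carbon–titanium bond should give the cyclobutanol 6-[(Z)-1-[(tert-butyldimethylsilyl)oxy]-3-iodo-5-(trimethylsilyl)pent-2-en-4-yn-2-yl]-3,3,5-trimethyl-2,4-dioxabicyclo[3.2.0]heptan-6-ol F1, with iodine cis to the carbinol carbon. Treatment of F1 with Pd(OAc)2, P(tBu)3 and Cs2CO3 in toluene at 80 °C then uses the established palladium chemistry of tertiary cyclobutanols: oxidative addition into the C–I bond, alkoxide binding, β-carbon elimination of the C8–C5 bond and reductive elimination to C4a, giving 15.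

**Step 2.**
- Risk: deprotonation on the benzyloxy-bearing side, or decomposition of the strained enolate before O-sulfonylation, which would give the regioisomeric enol triflate or little product.
- Fallback: it sets out from 3 and comes back at 5 by a Shapiro reaction. Condensation of 3 with 2,4,6-triisopropylbenzenesulfonohydrazide gives N'-[2-(benzyloxy)cyclobutylidene]-2,4,6-triisopropylbenzenesulfonohydrazide F2. Two equivalents of BuLi remove the N–H and the CH2 proton, and loss of sulfinate and nitrogen gives [4-(benzyloxy)cyclobut-1-en-1-yl]lithium F3. Iodomethane methylates F3 to 5, so no triflate is needed.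

**Step 7.**
- Risk: the lipase may discriminate poorly between the enantiomers of this compact bicyclic carbinol, leaving 9 of insufficient enantiomeric purity.
- Fallback: it sets out from 8 and comes back at 9 by a classical resolution. Racemic 8 is esterified with (S)-2-methoxy-2-phenylacetic acid (DCC, DMAP) to give the diastereomers (1S,5S,6S)-3,3,5-trimethyl-2,4-dioxabicyclo[3.2.0]heptan-6-yl (S)-2-methoxy-2-phenylacetate F4 and (1R,5R,6R)-3,3,5-trimethyl-2,4-dioxabicyclo[3.2.0]heptan-6-yl (S)-2-methoxy-2-phenylacetate F5. These are separated by chromatography or crystallization, and methanolysis of F4 (K2CO3, MeOH) returns 9.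

**Step 15.**
- Risk: competing 5-exo attack at C4, or gold-induced hydration or polymerization of the dienyne in the presence of three free hydroxyls.
- Fallback: it sets out from 19 and comes back at 20 through an amine relay. Diethylamine adds to the alkyne at C3 in the conjugate sense to give the enaminone (5S,6S)-3-[2-(diethylamino)penta-1,3-dien-1-yl]-5,6-dihydroxy-2-(hydroxymethyl)-6-methylcyclohex-2-en-1-one F6. Mild acid (PPTS, CH2Cl2) then lets the C1 hydroxyl displace the amine at C3 by addition–elimination, which can only give the six-membered ring.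

**Step 21.**
- Risk: acyl transfer between a di-ortho-substituted benzoyl chloride and a secondary alcohol next to a quaternary carbon may be slow. Longer exposure to amine base could then cause elimination across C5–C6 or acylation at C7.
- Fallback: it sets out from 20 and comes back at 28 by activating the alcohol instead of relying on the acyl donor. Heating 20 with Bu2SnO in toluene with removal of water gives the stannylene acetal (3aS,9aS)-2,2-dibutyl-3a-methyl-7-[(E)-prop-1-en-1-yl]-9,9a-dihydro-5H-[1,3,2]dioxastannolo[4,5-g]isochromen-4(3aH)-one F7. F7 is acylated by 27 at the secondary oxygen without added base, and aqueous work-up frees the C7 hydroxyl.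

## Further compounds

F1 | step 11 | 6-[(Z)-1-[(tert-butyldimethylsilyl)oxy]-3-iodo-5-(trimethylsilyl)pent-2-en-4-yn-2-yl]-3,3,5-trimethyl-2,4-dioxabicyclo[3.2.0]heptan-6-ol (1S,5S; carbinol configuration open) | C[C@]12OC(C)(C)O[C@H]1CC2(O)/C(CO[Si](C)(C)C(C)(C)C)=C(\I)C#C[Si](C)(C)C
F2 | step 2 | N'-[2-(benzyloxy)cyclobutylidene]-2,4,6-triisopropylbenzenesulfonohydrazide (racemic) | CC(C)c1cc(C(C)C)c(S(=O)(=O)NN=C2CCC2OCc2ccccc2)c(C(C)C)c1
F3 | step 2 | [4-(benzyloxy)cyclobut-1-en-1-yl]lithium (racemic) | [Li]C1=CCC1OCc1ccccc1
F4 | step 7 | (1S,5S,6S)-3,3,5-trimethyl-2,4-dioxabicyclo[3.2.0]heptan-6-yl (S)-2-methoxy-2-phenylacetate | C[C@]12OC(C)(C)O[C@H]1C[C@@H]2OC(=O)[C@@H](OC)c1ccccc1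
F5 | step 7 | (1R,5R,6R)-3,3,5-trimethyl-2,4-dioxabicyclo[3.2.0]heptan-6-yl (S)-2-methoxy-2-phenylacetate | C[C@@]12OC(C)(C)O[C@@H]1C[C@H]2OC(=O)[C@@H](OC)c1ccccc1
F6 | step 15 | (5S,6S)-3-[2-(diethylamino)penta-1,3-dien-1-yl]-5,6-dihydroxy-2-(hydroxymethyl)-6-methylcyclohex-2-en-1-one (3E; enamine geometry open) | C/C=C/C(N(CC)CC)=CC1=C(CO)C(=O)[C@@](C)(O)[C@@H](O)C1
F7 | step 21 | (3aS,9aS)-2,2-dibutyl-3a-methyl-7-[(E)-prop-1-en-1-yl]-9,9a-dihydro-5H-[1,3,2]dioxastannolo[4,5-g]isochromen-4(3aH)-one (dibutylstannylene acetal of 20) | C/C=C/C1=CC2=C(CO1)C(=O)[C@@]3(C)O[Sn](CCCC)(CCCC)O[C@H]3C2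
A1 | alternative 1 | ten-membered keto vinylogous ester, (Z)-2-[(E)-prop-1-enyl]-4,8-dioxo-1-oxacyclodec-2-ene with the C7 triethylsilyl ether and the C6 silyl-protected aryl ester | C/C=C/C1=C/C(=O)C[C@H](OC(=O)c2c(C)cc(O[Si](C)(C)C(C)(C)C)cc2OC)[C@](C)(O[Si](CC)(CC)CC)C(=O)CCO1
A2 | alternative 1 | bis-silyl ether of the target | C/C=C/C1=CC2=C(CO1)C(=O)[C@@](C)(O[Si](CC)(CC)CC)[C@@H](OC(=O)c3c(C)cc(O[Si](C)(C)C(C)(C)C)cc3OC)C2
A3 | alternative 2 | methoxymethyl dienol ether of the 3-(2-oxopent-3-enyl)cyclohexenone carrying the C6 acetoxyaryl ester | C/C=C/C(OCOC)=C/C1=CC(=O)[C@@](C)(O)[C@@H](OC(=O)c2c(C)cc(OC(C)=O)cc2OC)C1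
A4 | alternative 2 | phenol acetate of the target | C/C=C/C1=CC2=C(CO1)C(=O)[C@@](C)(O)[C@@H](OC(=O)c3c(C)cc(OC(C)=O)cc3OC)C2
A5 | alternative 3 | C4 triphenylphosphonium ylide of the bis-silylated cyclohexenone whose C1 oxygen is acylated by (E)-but-2-enoyl | C/C=C/C(=O)OCC1=C(C=P(c2ccccc2)(c2ccccc2)c2ccccc2)C[C@H](O[Si](C)(C)C(C)(C)C)[C@](C)(O[Si](CC)(CC)CC)C1=O
A6 | alternative 3 | bicyclic core with C6 tert-butyldimethylsilyl and C7 triethylsilyl ethers | C/C=C/C1=CC2=C(CO1)C(=O)[C@@](C)(O[Si](CC)(CC)CC)[C@@H](O[Si](C)(C)C(C)(C)C)C2
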